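**Plan** (oxolane numbered O1, C2–C5)

- Retrosynthesis: after the benzyl and acetate bonds, the oxolane is cut at O1–C5 and C2–C3 (aldehyde plus donor–acceptor cyclopropane), then at C3–C4 (carbene addition; the second carbene bond, C3–C5, is the one the annulation breaks again), then at the malonate ester C–O and at C4=C5 (olefination of the same aldehyde).
- Forward: Z-olefination and reduction join the three-carbon chain to the arene, the malonate half-ester and diazo group are added, one Rh-carbene step closes cyclopropane and γ-lactone together, the (3+2) annulation closes the oxolane, and ester removal, lactone reduction, acetylation and debenzylation finish.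
- Enabling feature: C5 (aryl-bearing, donor) and C3 (acceptor, later a CH2OAc carbon) stand 1,3 across C4 in the oxolane, and the cis CH2O groups on C3/C4 can be tied into a γ-lactone fused to that ring.
- Stereochemistry: Z-alkene gives the endo-aryl cyclopropane (stereospecific carbene addition); inversion at the donor carbon gives C4/C5 trans; the lactone tether gives C3/C4 cis; the envelope transition state puts the C2 aryl cis to the C5 aryl.

Key step: step 6

Remark: the target is meso (mirror plane through O1 and the C3–C4 midpoint; 2R,3S,4R,5S), so the drawn stereoisomer has no enantiomer and racemic intermediates lead to it.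

**Route**

Step 1
Reactants: 1 3,4-bis(benzyloxy)benzaldehyde; 2 methyl 2-[bis(2,2,2-trifluoroethoxy)phosphoryl]acetate
Product: 3 methyl (2Z)-3-[3,4-bis(benzyloxy)phenyl]prop-2-enoate
Conditions: KHMDS, 18-crown-6, THF, −78 °C
Reagents that add atoms: none
Why: Still–Gennari variant of the Horner–Wadsworth–Emmons olefination, in which the electron-poor bis(trifluoroethyl) phosphonate with a dissociated potassium counter-ion makes elimination faster than equilibration of the adducts, so an aryl aldehyde should give mainly the Z-enoate.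

Step 2
Reactants: 3 methyl (2Z)-3-[3,4-bis(benzyloxy)phenyl]prop-2-enoate
Product: 4 (2Z)-3-[3,4-bis(benzyloxy)phenyl]prop-2-en-1-ol
Conditions: DIBAL-H (2.5 equiv), CH2Cl2, −78 °C; Rochelle salt work-up
Reagents that add atoms: none
Why: DIBAL-H reduction of an α,β-unsaturated ester to the allylic alcohol (1,2-hydride delivery at low temperature), which leaves the Z double bond and the benzyl ethers untouched.

Step 3
Reactants: 4 (2Z)-3-[3,4-bis(benzyloxy)phenyl]prop-2-en-1-ol; 5 methyl 3-chloro-3-oxopropanoate
Product: 6 (2Z)-3-[3,4-bis(benzyloxy)phenyl]prop-2-en-1-yl methyl propanedioate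
Conditions: pyridine, CH2Cl2, 0 °C
Reagents that add atoms: none
Why: O-acylation of a primary allylic alcohol by an acid chloride under mild base, which installs the malonate half-ester without ionising the electron-rich allylic system or changing the alkene geometry.

Step 4
Reactants: 6 (2Z)-3-[3,4-bis(benzyloxy)phenyl]prop-2-en-1-yl methyl propanedioate
Product: 7 (2Z)-3-[3,4-bis(benzyloxy)phenyl]prop-2-en-1-yl methyl 2-diazopropanedioate
Conditions: p-ABSA, Et3N, MeCN, 0 °C to rt
Reagents that add atoms: 4-acetamidobenzenesulfonyl azide, CC(=O)Nc1ccc(cc1)S(=O)(=O)N=[N+]=[N-]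
Why: Regitz diazo transfer from a sulfonyl azide to the doubly activated methylene of the malonate, which runs under mild amine base and tolerates the alkene and the benzyl ethers.

Step 5
Reactants: 7 (2Z)-3-[3,4-bis(benzyloxy)phenyl]prop-2-en-1-yl methyl 2-diazopropanedioate
Product: 8 rac-methyl 6-endo-[3,4-bis(benzyloxy)phenyl]-2-oxo-3-oxabicyclo[3.1.0]hexane-1-carboxylate (aryl cis to C4H2)
Conditions: Rh2(esp)2 (1 mol%), CH2Cl2, slow addition of 7, 40 °C
Reagents that add atoms: none
Why: rhodium(II)-carbenoid intramolecular cyclopropanation of an allyl diazomalonate, a concerted and therefore stereospecific syn addition in which the Z-alkene places the aryl group cis to the lactone CH2 (endo) and the tether fixes the cis ring fusion, the product being racemic.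

Step 6
Reactants: 8 rac-methyl 6-endo-[3,4-bis(benzyloxy)phenyl]-2-oxo-3-oxabicyclo[3.1.0]hexane-1-carboxylate; 1 3,4-bis(benzyloxy)benzaldehyde
Product: 9 rac-methyl 4-exo,6-exo-bis[3,4-bis(benzyloxy)phenyl]-3-oxotetrahydro-1H-furo[3,4-c]furan-3a(3H)-carboxylate (cis-fused; both aryl groups on the face opposite the lactone ring)
Conditions: Sn(OTf)2 (10 mol%), 4 Å MS, CH2Cl2, −40 to 0 °C, slow addition of 8 to 1 and the catalyst
Reagents that add atoms: none
Why: Sn(OTf)2 chelates the lactone and ester carbonyls of 8 and polarises the benzylic C1–C6 bond, the carbonyl oxygen of 1 attacks C6 from the side opposite C1 in an SN2-like, strain-releasing step, and after bond rotation the tin enolate adds to the oxocarbenium carbon. The closest known reaction is the Lewis-acid-catalysed (3+2) annulation of 2-arylcyclopropane-1,1-diesters, 2,3-disubstituted ones included, with aldehydes to 2,5-cis-tetrahydrofurans; here one ester is tied back as the fused lactone. The oxolane closes through its C3a–C4 bond in an aldol-type 5-(enolexo)-endo-trig attack on the oxocarbenium ion. C6 is set by stereospecific inversion of the endo-aryl centre (the aryl ends up exo, trans to the lactone CH2), C3a by the lactone tether, which allows only a cis-fused 5/5 system, and C4 by the envelope transition state that keeps the aldehyde aryl pseudo-equatorial, cis to the C6 aryl and on the convex face. The step needs cleavage of C1–C6 and not C1–C5, and capture before the benzylic centre ionises; the aryl donor secures the first, and low temperature together with slow addition of 8 to the aldehyde, which keeps the nucleophile in local excess while the two partners are used in equimolar amounts, supports the second.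

Step 7
Reactants: 9 rac-methyl 4-exo,6-exo-bis[3,4-bis(benzyloxy)phenyl]-3-oxotetrahydro-1H-furo[3,4-c]furan-3a(3H)-carboxylate
Product: 10 rac-4-exo,6-exo-bis[3,4-bis(benzyloxy)phenyl]tetrahydro-1H,3H-furo[3,4-c]furan-1-one (cis-fused)
Conditions: LiCl, H2O (2 equiv), DMSO, 140 °C
Reagents that add atoms: none
Why: Krapcho demethoxycarbonylation, in which chloride demethylates the ester, the β-carbonyl carboxylate loses CO2 and the lactone enolate is protonated to the only accessible cis-fused ring junction, so the new C–H is fixed by the tether and the two benzylic centres are not touched.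

Step 8
Reactants: 10 rac-4-exo,6-exo-bis[3,4-bis(benzyloxy)phenyl]tetrahydro-1H,3H-furo[3,4-c]furan-1-one
Product: 11 meso-[(2R,3S,4R,5S)-2,5-bis[3,4-bis(benzyloxy)phenyl]oxolane-3,4-diyl]dimethanol
Conditions: LiAlH4, THF, 0 °C to rt; aqueous NaOH work-up (no acid)
Reagents that add atoms: none
Why: LiAlH4 reduction of a γ-lactone to the 1,4-diol, which touches no stereocentre and turns the racemic lactone into a single meso diol, a non-acidic work-up avoiding ionisation of the benzylic ether bonds.

Step 9
Reactants: 11 meso-[(2R,3S,4R,5S)-2,5-bis[3,4-bis(benzyloxy)phenyl]oxolane-3,4-diyl]dimethanol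
Product: 12 meso-[(2R,3S,4R,5S)-2,5-bis[3,4-bis(benzyloxy)phenyl]oxolane-3,4-diyl]bis(methylene) diacetate
Conditions: Ac2O, pyridine, DMAP (cat.), CH2Cl2, rt
Reagents that add atoms: acetic anhydride, CC(=O)OC(C)=O
Why: DMAP-catalysed O-acetylation of two primary alcohols, the only nucleophilic sites in the molecule.

Step 10
Reactants: 12 meso-[(2R,3S,4R,5S)-2,5-bis[3,4-bis(benzyloxy)phenyl]oxolane-3,4-diyl]bis(methylene) diacetate
Product: 13 [(2R,3S,4R,5S)-2,5-bis(3,4-dihydroxyphenyl)oxolane-3,4-diyl]bis(methylene) diacetate (CNP0416169.1)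
Conditions: H2 (1 atm), 10% Pd/C, EtOAc, rt
Reagents that add atoms: none
Why: palladium-catalysed hydrogenolysis of the four aryl benzyl ethers, which under neutral conditions at 1 atm should be cleaved much faster than the hindered ring benzylic C–O bonds while the alkyl acetates are inert, the reaction being stopped once the benzyl ethers are consumed.

**Compound list**

1 | 3,4-bis(benzyloxy)benzaldehyde | O=Cc1ccc(OCc2ccccc2)c(OCc2ccccc2)c1 | starting material
2 | methyl 2-[bis(2,2,2-trifluoroethoxy)phosphoryl]acetate | COC(=O)CP(=O)(OCC(F)(F)F)OCC(F)(F)F | starting material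
3 | methyl (2Z)-3-[3,4-bis(benzyloxy)phenyl]prop-2-enoate | COC(=O)/C=C\c1ccc(OCc2ccccc2)c(OCc2ccccc2)c1 | intermediate
4 | (2Z)-3-[3,4-bis(benzyloxy)phenyl]prop-2-en-1-ol | OC/C=C\c1ccc(OCc2ccccc2)c(OCc2ccccc2)c1 | intermediate
5 | methyl 3-chloro-3-oxopropanoate | COC(=O)CC(=O)Cl | starting material
6 | (2Z)-3-[3,4-bis(benzyloxy)phenyl]prop-2-en-1-yl methyl propanedioate | COC(=O)CC(=O)OC/C=C\c1ccc(OCc2ccccc2)c(OCc2ccccc2)c1 | intermediate
7 | (2Z)-3-[3,4-bis(benzyloxy)phenyl]prop-2-en-1-yl methyl 2-diazopropanedioate | COC(=O)C(=[N+]=[N-])C(=O)OC/C=C\c1ccc(OCc2ccccc2)c(OCc2ccccc2)c1 | intermediate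
8 | rac-methyl 6-endo-[3,4-bis(benzyloxy)phenyl]-2-oxo-3-oxabicyclo[3.1.0]hexane-1-carboxylate | O=C1OC[C@@H]2[C@H](c3ccc(OCc4ccccc4)c(OCc4ccccc4)c3)[C@]12C(=O)OC | intermediate
9 | rac-methyl 4-exo,6-exo-bis[3,4-bis(benzyloxy)phenyl]-3-oxotetrahydro-1H-furo[3,4-c]furan-3a(3H)-carboxylate | O=C1OC[C@@H]2[C@@H](c3ccc(OCc4ccccc4)c(OCc4ccccc4)c3)O[C@@H](c3ccc(OCc4ccccc4)c(OCc4ccccc4)c3)[C@]12C(=O)OC | intermediate
10 | rac-4-exo,6-exo-bis[3,4-bis(benzyloxy)phenyl]tetrahydro-1H,3H-furo[3,4-c]furan-1-one | O=C1OC[C@@H]2[C@@H](c3ccc(OCc4ccccc4)c(OCc4ccccc4)c3)O[C@@H](c3ccc(OCc4ccccc4)c(OCc4ccccc4)c3)[C@H]12 | intermediate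
11 | meso-[(2R,3S,4R,5S)-2,5-bis[3,4-bis(benzyloxy)phenyl]oxolane-3,4-diyl]dimethanol | OC[C@@H]1[C@H](CO)[C@@H](c2ccc(OCc3ccccc3)c(OCc3ccccc3)c2)O[C@H]1c1ccc(OCc2ccccc2)c(OCc2ccccc2)c1 | intermediate
12 | meso-[(2R,3S,4R,5S)-2,5-bis[3,4-bis(benzyloxy)phenyl]oxolane-3,4-diyl]bis(methylene) diacetate | CC(=O)OC[C@@H]1[C@H](COC(C)=O)[C@@H](c2ccc(OCc3ccccc3)c(OCc3ccccc3)c2)O[C@H]1c1ccc(OCc2ccccc2)c(OCc2ccccc2)c1 | intermediate
13 | [(2R,3S,4R,5S)-2,5-bis(3,4-dihydroxyphenyl)oxolane-3,4-diyl]bis(methylene) diacetate (meso) | CC(=O)OC[C@@H]1[C@H](COC(C)=O)[C@@H](c2ccc(O)c(O)c2)O[C@H]1c1ccc(O)c(O)c1 | target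

**Step count and risks**

Total steps: 10. Longest linear sequence: 10 steps (1 to 13; aldehyde 1 enters a second time in step 6).

Steps most likely to fail:

1. Step 6 (annulation). The very electron-rich benzylic cyclopropane carbon may ionise before the aldehyde captures it, so that the donor centre is scrambled and the stereospecific transfer is lost. The fallback moves stereocontrol from this kinetic event to a thermodynamic one at the monocyclic stage. It sets out from 8 (with 1): the annulation is run without regard to stereospecificity (for instance Sc(OTf)3 at rt), and the material containing the 6-endo-aryl epimer of 9 F1 is taken through the same demethoxycarbonylation to the 4-endo-aryl lactone F2, LiAlH4 reduction to the 4,5-cis diol F3 and acetylation to the 4,5-cis diacetate F4. BF3·OEt2 in CH2Cl2 at low temperature then ionises the electron-rich benzylic C–O bond of F4 reversibly and should funnel it into the isomer with each aryl trans to its neighbour, which is 12, where the route is rejoined. Acid equilibration of 3,4-cis-2,5-diaryloxolanes to this arrangement is established lignan chemistry. It is done on the diacetate and not on the diol, whose free hydroxyl groups could capture the benzylic cation.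

2. Step 5 (cyclopropanation). The tethered carbenoid may be diverted into carbene dimerisation, addition to the electron-rich arene or insertion into the benzylic C–H bonds of the ethers, or the strained endo-aryl product may open on the Lewis-acidic catalyst. The fallback inverts the order of ring formation: intermolecular cyclopropane first, lactone second. It sets out from 4: silylation (TBSCl, imidazole) gives the Z-cinnamyl silyl ether F5. Rh2(esp)2-catalysed cyclopropanation of F5 with dimethyl diazomalonate, stereospecific for the Z-alkene, gives the cis-cyclopropane diester F6. Desilylation (TBAF buffered with AcOH) frees the hydroxymethyl group, which lactonises onto the ester cis to it and returns 8.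

3. Step 7 (demethoxycarbonylation). The lactone enolate formed at 140 °C may expel the ring oxygen by β-elimination (retro-oxa-Michael opening of the oxolane), which would scramble the adjacent benzylic centre or destroy the ring. The fallback removes the ester through the free acid and not through a hot enolate. It sets out from 9: LiOH in aqueous THF hydrolyses both acyl groups (no enolisable centre is present at this point), and acidification re-closes the γ-lactone to the lactone acid F7. Heating F7 in toluene at about 100 °C decarboxylates the β-carbonyl acid through a cyclic transition state and gives the cis-fused lactone 10.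

**Further compounds**

F1 | step 6 | rac-methyl 4-exo,6-endo-bis[3,4-bis(benzyloxy)phenyl]-3-oxotetrahydro-1H-furo[3,4-c]furan-3a(3H)-carboxylate | O=C1OC[C@@H]2[C@H](c3ccc(OCc4ccccc4)c(OCc4ccccc4)c3)O[C@@H](c3ccc(OCc4ccccc4)c(OCc4ccccc4)c3)[C@]12C(=O)OC
F2 | step 6 | rac-4-endo,6-exo-bis[3,4-bis(benzyloxy)phenyl]tetrahydro-1H,3H-furo[3,4-c]furan-1-one | O=C1OC[C@@H]2[C@H](c3ccc(OCc4ccccc4)c(OCc4ccccc4)c3)O[C@@H](c3ccc(OCc4ccccc4)c(OCc4ccccc4)c3)[C@H]12
F3 | step 6 | rac-[2,3-trans-3,4-cis-4,5-cis-2,5-bis[3,4-bis(benzyloxy)phenyl]oxolane-3,4-diyl]dimethanol | OC[C@@H]1[C@H](CO)[C@H](c2ccc(OCc3ccccc3)c(OCc3ccccc3)c2)O[C@H]1c1ccc(OCc2ccccc2)c(OCc2ccccc2)c1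
F4 | step 6 | rac-[2,3-trans-3,4-cis-4,5-cis-2,5-bis[3,4-bis(benzyloxy)phenyl]oxolane-3,4-diyl]bis(methylene) diacetate | CC(=O)OC[C@@H]1[C@H](COC(C)=O)[C@H](c2ccc(OCc3ccccc3)c(OCc3ccccc3)c2)O[C@H]1c1ccc(OCc2ccccc2)c(OCc2ccccc2)c1
F5 | step 5 | tert-butyl{[(2Z)-3-[3,4-bis(benzyloxy)phenyl]prop-2-en-1-yl]oxy}dimethylsilane | CC(C)(C)[Si](C)(C)OC/C=C\c1ccc(OCc2ccccc2)c(OCc2ccccc2)c1
F6 | step 5 | rac-dimethyl cis-2-[3,4-bis(benzyloxy)phenyl]-3-{[tert-butyl(dimethyl)silyl]oxymethyl}cyclopropane-1,1-dicarboxylate | COC(=O)C1(C(=O)OC)[C@@H](c2ccc(OCc3ccccc3)c(OCc3ccccc3)c2)[C@H]1CO[Si](C)(C)C(C)(C)C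
F7 | step 7 | rac-4-exo,6-exo-bis[3,4-bis(benzyloxy)phenyl]-3-oxotetrahydro-1H-furo[3,4-c]furan-3a(3H)-carboxylic acid | O=C1OC[C@@H]2[C@@H](c3ccc(OCc4ccccc4)c(OCc4ccccc4)c3)O[C@@H](c3ccc(OCc4ccccc4)c(OCc4ccccc4)c3)[C@]12C(=O)O
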